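**Retrosynthetic overview**
1. Target ⇒ (fluoride; LiCl) protected 7‑endo‑prenyl bicycle 35 ⇒ (Wittig; exo‑face CuH; Pd formylation) C7‑exocyclic enol triflate 32, so that C7–H is delivered last, from the exo face.
2. Ring B (C5–C6–C7–C8–C1–C9) is disconnected at two bonds: C1–C8 by a dearomative [3,3] Claisen shift from O2, and C5–C6 by intramolecular Michael addition, both from the flat aryl ether 29 in one operation.
3. Enabling feature: ring A (C1–C2–C3–C4–C5–C9) is a dearomatised acylphloroglucinol in which O2 is ortho to C1 and para to C5, and C9–O lies between C1 and C5. A 2‑formylprenyl unit on O2 can therefore only place CMe2 (C8) on C1 and CH2 (C6) on C5, and C9–O becomes the bridging ketone.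
4. Arene 29 ⇐ three successive directed ortho‑metalations of bis‑MOM 5‑methoxyresorcinol (C1 chain; C5 (S)‑lavandulyl from an Evans alkylation; C3 aroyl), then O9 acetylation and O2 Mitsunobu etherification.
5. Ring order: both benzene rings are bought; ring A is dearomatised and ring B is closed last, in step 17.

Key step: step 17

**Remarks**
- Numbering follows the polyprenylated acylphloroglucinols: C1 = bridgehead with the hydroxyalkyl chain, C2–C3–C4 = acyl‑trione bridge, C5 = bridgehead with the lavandulyl group, C6/C7/C8 = CH2/CH(prenyl)/CMe2, C9 = bridging ketone; oxygens carry the number of their carbon.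
- Assumption: the enol tautomer of the β‑triketone is drawn as in the target SMILES, and the exocyclic C7 alkenes (31–33) are drawn E as the expected isomers; neither affects the outcome.
- The lavandulyl unit has the spatial arrangement of (S)‑lavandulol; once its CH2 is bound to carbon instead of O or I, the CIP label of that centre reads R.
- In step 17 the ligand antipode is not specified; the sense of induction would have to be assigned by experiment, and both antipodes are available.

**Route**

Step 1
Reactants: 1 (S)-4-benzyl-1,3-oxazolidin-2-one; 2 3-methylbut-2-enoyl chloride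
Product: 4 (S)-4-benzyl-3-(3-methylbut-2-enoyl)-1,3-oxazolidin-2-one, via lithium oxazolidinide 3 (not isolated)
Conditions: n-BuLi, THF, −78 °C; then 2, −78 → 0 °C
Reagents that add atoms: none
Why: N‑acylation of the lithiated Evans auxiliary with an acid chloride is the standard entry to N‑enoyl oxazolidinones.

Step 2
Reactants: 4 N‑senecioyl oxazolidinone; 5 prenyl bromide
Product: 7 (4S)-4-benzyl-3-[(2S)-5-methyl-2-(prop-1-en-2-yl)hex-4-enoyl]-1,3-oxazolidin-2-one, via sodium dienolate 6 (not isolated)
Conditions: NaHMDS, THF, −78 °C; then 5, −78 → −30 °C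
Reagents that add atoms: none
Why: Deconjugative Evans alkylation: γ‑deprotonation gives the chelated Z‑dienolate, which is alkylated at the α‑carbon on the face opposite the benzyl group, which should set the (S) centre and leave the isopropenyl group.

Step 3
Reactants: 7 alkylated imide
Product: 8 (S)-lavandulol
Conditions: LiBH4, MeOH (1 equiv), Et2O, 0 °C
Reagents that add atoms: none
Why: Reductive cleavage of the N‑acyl oxazolidinone with lithium borohydride should give the primary alcohol without touching the β,γ‑unsaturation or the stereocentre.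

Step 4
Reactants: 8 (S)-lavandulol
Product: 9 (S)-lavandulyl iodide
Conditions: PPh3, I2, imidazole, CH2Cl2, 0 °C → rt
Reagents that add atoms: iodine, II
Why: Appel‑type iodination of a primary alcohol proceeds at CH2 and does not involve the adjacent stereocentre.

Step 5
Reactants: 10 3-methylbutane-1,3-diol
Product: 11 4-iodo-2-methylbutan-2-ol
Conditions: PPh3, I2, imidazole, CH2Cl2, 0 °C
Reagents that add atoms: iodine, II
Why: Appel iodination is selective for the primary hydroxyl; the tertiary one cannot undergo SN2 displacement.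

Step 6
Reactants: 11 4-iodo-2-methylbutan-2-ol
Product: 12 tert-butyl[(4-iodo-2-methylbutan-2-yl)oxy]dimethylsilane
Conditions: TBSOTf, 2,6-lutidine, CH2Cl2, 0 °C
Reagents that add atoms: tert-butyldimethylsilyl trifluoromethanesulfonate, CC(C)(C)[Si](C)(C)OS(=O)(=O)C(F)(F)F
Why: Silyl triflate with a hindered pyridine base is the standard silylation of tertiary alcohols.

Step 7
Reactants: 13 methyl 3,4-dihydroxybenzoate
Product: 14 methyl 3,4-bis(triisopropylsilyloxy)benzoate
Conditions: TIPSCl, imidazole, DMF, 50 °C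
Reagents that add atoms: chlorotriisopropylsilane, CC(C)[Si](Cl)(C(C)C)C(C)C
Why: Standard silylation of phenols; the TIPS ethers are chosen to survive organolithium, alkoxide and Lewis acid steps.

Step 8
Reactants: 15 diethyl 2-(propan-2-ylidene)malonate
Product: 16 2-(propan-2-ylidene)propane-1,3-diol
Conditions: DIBAL-H, CH2Cl2, −78 → 0 °C; Rochelle salt
Reagents that add atoms: none
Why: DIBAL reduces both ester groups of the alkylidene malonate by 1,2‑addition and should leave the tetrasubstituted alkene untouched.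

Step 9
Reactants: 16 2-(propan-2-ylidene)propane-1,3-diol
Product: 17 2-(hydroxymethyl)-3-methylbut-2-enal
Conditions: activated MnO2, CH2Cl2, rt
Reagents that add atoms: none
Why: Allylic oxidation with MnO2 should stop at the mono‑aldehyde, because the enal formed makes the second CH2OH part of an electron‑poor allylic system.

Step 10
Reactants: 18 5-methoxyresorcinol
Product: 19 1-methoxy-3,5-bis(methoxymethoxy)benzene
Conditions: MOMCl, i-Pr2NEt, CH2Cl2, 0 °C → rt
Reagents that add atoms: chloromethyl methyl ether, COCCl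
Why: Standard MOM protection; the MOM groups are the ortho‑directing groups for the three metalations, and the methyl ether marks O4.

Step 11
Reactants: 19 bis-MOM arene; 12 silyl‑protected iodide
Product: 21 arene with the C1 chain (between the two OMOM groups), via aryllithium 20 (not isolated)
Conditions: n-BuLi, THF, 0 °C; then 12, −78 °C → rt
Reagents that add atoms: none
Why: Directed ortho‑metalation occurs at the position flanked by two MOM ethers, and the aryllithium is alkylated by the unhindered primary iodide (SN2).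

Step 12
Reactants: 21 mono‑alkylated arene; 9 (S)-lavandulyl iodide
Product: 24 lavandulyl arene (lavandulyl between OMe and OMOM), via aryllithium 22 (not isolated), via arylmagnesium bromide 23 (not isolated)
Conditions: n-BuLi, TMEDA, THF, 0 °C; MgBr2·OEt2; then 9, Li2CuCl4 (5 mol%), −20 °C → rt
Reagents that add atoms: none
Why: Second ortho‑metalation at one of the two equivalent OMe/OMOM‑flanked positions, then copper‑catalysed (Kochi‑type) coupling of the aryl Grignard with the β‑branched primary iodide, which should suppress the E2 elimination an aryllithium would cause and does not touch the stereocentre.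

Step 13
Reactants: 24 lavandulyl arene; 14 methyl 3,4-bis(triisopropylsilyloxy)benzoate
Product: 26 fully substituted benzophenone, via aryllithium 25 (not isolated)
Conditions: n-BuLi, THF, −20 → 0 °C; then added to 14, −78 → 0 °C
Reagents that add atoms: none
Why: Third ortho‑metalation at the last ring C–H (flanked by OMe and OMOM) and acylation by the ester; the 2,6‑dioxygenated diaryl ketone is too hindered for a second addition.

Step 14
Reactants: 26 bis-MOM benzophenone
Product: 27 O2,O9-diol
Conditions: ZnBr2, n-PrSH, CH2Cl2, 0 °C, 10 min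
Reagents that add atoms: none
Why: Zinc bromide with a thiol cleaves aryl MOM ethers within minutes, conditions under which aryl TIPS ethers, the tertiary TBS ether and the alkenes should survive.

Step 15
Reactants: 27 diol
Product: 28 O9-acetate
Conditions: Ac2O (1.1 equiv), pyridine, CH2Cl2, 0 °C
Reagents that add atoms: acetic anhydride, CC(=O)OC(C)=O
Why: Acylation should take place at the O9 phenol, because the O2 phenol is held in a hydrogen bond to the aroyl carbonyl (selective acylation of the non‑chelated hydroxyl).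

Step 16
Reactants: 28 O9-acetate; 17 2-(hydroxymethyl)-3-methylbut-2-enal
Product: 29 O2 (2-formyl-3-methylbut-2-enyl) aryl ether
Conditions: PPh3, DIAD, THF, 0 °C → rt
Reagents that add atoms: none
Why: Mitsunobu etherification of the remaining phenol with a primary allylic alcohol runs under neutral conditions that leave the aryl acetate in place.

Step 17
Reactants: 29 aryl allyl ether
Product: 32 bicyclic (E)-enol triflate, via ortho-dienone 30 (not isolated), via potassium aldehyde enolate 31 (not isolated)
Conditions: Cu(OTf)2 (10 mol%), t-Bu-box (12 mol%, the appropriate enantiomer to give 30), 4 Å MS, CH2Cl2, −20 °C → rt; then THF, KOt-Bu (1.05 equiv), −78 → −20 °C; then PhNTf2, −78 → 0 °C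
Reagents that add atoms: N-phenylbis(trifluoromethanesulfonimide), O=S(=O)(N(c1ccccc1)S(=O)(=O)C(F)(F)F)C(F)(F)F
Why: Proposed new method: the chiral Cu(II) Lewis acid chelates O2 and the aroyl carbonyl and should trigger a dearomative ortho‑[3,3] Claisen shift that moves the CMe2 terminus from O2 to C1 (the hindered C1–C8 bond between two quaternary carbons is made by the sigmatropic step), giving dienone 30; KOt‑Bu then cleaves the C9 enol acetate, the enolate adds through C5 to the terminal CH2 of the 2‑formylallyl unit (C5–C6), and aldehyde enolate 31 is O‑triflated. The closest known reaction types are Lewis‑acid‑catalysed enantioselective dearomative Claisen rearrangements of allyl aryl ethers with an ortho carbonyl as chelating group, Claisen/Diels–Alder cascades that trap the ortho‑dienone in situ, and base‑mediated alkylative dearomatisation–annulation of acylphloroglucinols with α‑(acyloxymethyl) enals. Ring B is closed by a 6‑endo‑trig Michael addition. C1 is set by the catalyst‑controlled face of the [3,3] shift, C5 follows because the three‑carbon bridge can only span the face on which C8 already sits, and C7 stays sp2. The step needs C1 over C3 in the shift and C5 over C3 in the Michael addition: C3 is deactivated by its two acyl neighbours and has no enolate character, and a competing Cope shift of 30 to C5 would only carry the same unit to the para carbon on the same face and converge on 32. Regiochemistry (CMe2 on C1, CH2 on C5) is secured by placing the allyl unit on O2, with O4 blocked as methyl ether and O9 held as the acetate that later releases the enolate.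

Step 18
Reactants: 32 enol triflate
Product: 33 exocyclic (E)-enal
Conditions: Pd(PPh3)4 (5 mol%), CO (1 atm), Bu3SnH (slow addition), LiCl, THF, 50 °C
Reagents that add atoms: carbon monoxide, [C-]#[O+]
Why: Palladium‑catalysed reductive carbonylation (formylation) of an alkenyl triflate: oxidative addition, CO insertion and hydride transfer from tin should give the enal with retention of alkene geometry.

Step 19
Reactants: 33 enal
Product: 34 7-endo (2-oxoethyl) bicycle
Conditions: [(Ph3P)CuH]6 (0.5 equiv), benzene, H2O (2 equiv), rt; aq. NH4Cl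
Reagents that add atoms: none
Why: Conjugate reduction with Stryker's reagent; the bulky copper hydride should attack C7 from the open exo face (the endo face is shielded by the C2–C3–C4 bridge), so that the CH2CHO group ends endo, which is the C7 configuration of the target, while isolated alkenes and the vinylogous ester are inert.

Step 20
Reactants: 34 aldehyde
Product: 35 7-endo-prenyl bicycle (O4 methyl ether; silyl‑protected)
Conditions: i-PrPPh3I, n-BuLi, THF, 0 °C; then 34, −78 → 0 °C
Reagents that add atoms: isopropyltriphenylphosphonium iodide, CC(C)[P+](c1ccccc1)(c1ccccc1)c1ccccc1.[I-]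
Why: Wittig olefination with the unstabilised isopropylidene ylide converts the aldehyde into the prenyl group; the hindered ketones and the vinylogous ester should not react.

Step 21
Reactants: 35 O4 methyl ether
Product: 36 silyl‑protected target (free enolised β‑triketone)
Conditions: LiCl, DMSO, 120 °C; aq. citric acid
Reagents that add atoms: none
Why: SN2 demethylation of the vinylogous methyl ester by chloride (Krapcho type), the usual unmasking of O‑methylated bicyclic acylphloroglucinols.

Step 22
Reactants: 36 silyl‑protected target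
Product: 37 target (CNP0148616.1)
Conditions: TBAF (excess), THF, 0 → 50 °C, argon; AcOH quench
Reagents that add atoms: none
Why: Fluoride cleaves both aryl TIPS ethers and the tertiary TBS ether under conditions that should not isomerise the alkenes or cyclise the tertiary alcohol onto the enol.

**Compound list**
1 | (S)-4-benzyl-1,3-oxazolidin-2-one | O=C1N[C@@H](Cc2ccccc2)CO1 | starting material
2 | 3-methylbut-2-enoyl chloride | CC(C)=CC(=O)Cl | starting material
3 | lithium salt of 1 | [Li+].O=C1[N-][C@@H](Cc2ccccc2)CO1 | intermediate (not isolated)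
4 | (S)-4-benzyl-3-(3-methylbut-2-enoyl)-1,3-oxazolidin-2-one | CC(C)=CC(=O)N1[C@@H](Cc2ccccc2)COC1=O | intermediate
5 | 1-bromo-3-methylbut-2-ene (prenyl bromide) | CC(C)=CCBr | starting material
6 | sodium (Z)-dienolate of 4 | [Na+].C=C(C)/C=C(\[O-])N1[C@@H](Cc2ccccc2)COC1=O | intermediate (not isolated)
7 | (4S)-4-benzyl-3-[(2S)-5-methyl-2-(prop-1-en-2-yl)hex-4-enoyl]-1,3-oxazolidin-2-one | C=C(C)[C@H](CC=C(C)C)C(=O)N1[C@@H](Cc2ccccc2)COC1=O | intermediate
8 | (S)-lavandulol, (2S)-5-methyl-2-(prop-1-en-2-yl)hex-4-en-1-ol | C=C(C)[C@H](CC=C(C)C)CO | intermediate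
9 | (S)-lavandulyl iodide, (3S)-3-(iodomethyl)-2,6-dimethylhepta-1,5-diene | C=C(C)[C@H](CC=C(C)C)CI | intermediate
10 | 3-methylbutane-1,3-diol | CC(C)(O)CCO | starting material
11 | 4-iodo-2-methylbutan-2-ol | CC(C)(O)CCI | intermediate
12 | tert-butyl[(4-iodo-2-methylbutan-2-yl)oxy]dimethylsilane | CC(C)(CCI)O[Si](C)(C)C(C)(C)C | intermediate
13 | methyl 3,4-dihydroxybenzoate | COC(=O)c1ccc(O)c(O)c1 | starting material
14 | methyl 3,4-bis(triisopropylsilyloxy)benzoate | COC(=O)c1ccc(O[Si](C(C)C)(C(C)C)C(C)C)c(O[Si](C(C)C)(C(C)C)C(C)C)c1 | intermediate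
15 | diethyl 2-(propan-2-ylidene)malonate | CCOC(=O)C(=C(C)C)C(=O)OCC | starting material
16 | 2-(propan-2-ylidene)propane-1,3-diol | CC(C)=C(CO)CO | intermediate
17 | 2-(hydroxymethyl)-3-methylbut-2-enal | CC(C)=C(CO)C=O | intermediate
18 | 5-methoxyresorcinol | COc1cc(O)cc(O)c1 | starting material
19 | 1-methoxy-3,5-bis(methoxymethoxy)benzene | COCOc1cc(OC)cc(OCOC)c1 | intermediate
20 | 4-methoxy-2,6-bis(methoxymethoxy)phenyllithium | COCOc1cc(OC)cc(OCOC)c1[Li] | intermediate (not isolated)
21 | tert-butyl({4-[4-methoxy-2,6-bis(methoxymethoxy)phenyl]-2-methylbutan-2-yl}oxy)dimethylsilane | COCOc1cc(OC)cc(OCOC)c1CCC(C)(C)O[Si](C)(C)C(C)(C)C | intermediate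
22 | aryllithium from 21 (Li between OMe and OMOM) | COCOc1c([Li])c(OC)cc(OCOC)c1CCC(C)(C)O[Si](C)(C)C(C)(C)C | intermediate (not isolated)
23 | arylmagnesium bromide from 22 | COCOc1c([Mg]Br)c(OC)cc(OCOC)c1CCC(C)(C)O[Si](C)(C)C(C)(C)C | intermediate (not isolated)
24 | 1-methoxy-3,5-bis(methoxymethoxy)-4-[3-(tert-butyldimethylsilyloxy)-3-methylbutyl]-2-[(2R)-5-methyl-2-(prop-1-en-2-yl)hex-4-enyl]benzene | COCOc1c(C[C@@H](CC=C(C)C)C(C)=C)c(OC)cc(OCOC)c1CCC(C)(C)O[Si](C)(C)C(C)(C)C | intermediate
25 | aryllithium from 24 (Li at the last ring C–H) | COCOc1c(C[C@@H](CC=C(C)C)C(C)=C)c(OC)c([Li])c(OCOC)c1CCC(C)(C)O[Si](C)(C)C(C)(C)C | intermediate (not isolated)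
26 | {3-[3-(tert-butyldimethylsilyloxy)-3-methylbutyl]-6-methoxy-2,4-bis(methoxymethoxy)-5-[(2R)-5-methyl-2-(prop-1-en-2-yl)hex-4-enyl]phenyl}[3,4-bis(triisopropylsilyloxy)phenyl]methanone | COCOc1c(C[C@@H](CC=C(C)C)C(C)=C)c(OC)c(C(=O)c2ccc(O[Si](C(C)C)(C(C)C)C(C)C)c(O[Si](C(C)C)(C(C)C)C(C)C)c2)c(OCOC)c1CCC(C)(C)O[Si](C)(C)C(C)(C)C | intermediate
27 | the 2,4-dihydroxy analogue of 26 (O2–H and O9–H free) | Oc1c(C[C@@H](CC=C(C)C)C(C)=C)c(OC)c(C(=O)c2ccc(O[Si](C(C)C)(C(C)C)C(C)C)c(O[Si](C(C)C)(C(C)C)C(C)C)c2)c(O)c1CCC(C)(C)O[Si](C)(C)C(C)(C)C | intermediate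
28 | O9-acetate of 27 (4-acetoxy-2-hydroxy) | CC(=O)Oc1c(C[C@@H](CC=C(C)C)C(C)=C)c(OC)c(C(=O)c2ccc(O[Si](C(C)C)(C(C)C)C(C)C)c(O[Si](C(C)C)(C(C)C)C(C)C)c2)c(O)c1CCC(C)(C)O[Si](C)(C)C(C)(C)C | intermediate
29 | O2 (2-formyl-3-methylbut-2-enyl) ether of 28 | CC(=O)Oc1c(C[C@@H](CC=C(C)C)C(C)=C)c(OC)c(C(=O)c2ccc(O[Si](C(C)C)(C(C)C)C(C)C)c(O[Si](C(C)C)(C(C)C)C(C)C)c2)c(OCC(C=O)=C(C)C)c1CCC(C)(C)O[Si](C)(C)C(C)(C)C | intermediate
30 | ortho-dienone: C1 quaternary (chain and 1,1-dimethyl-2-formylallyl), C2 ketone, C4 methyl enol ether, C9 enol acetate; C1 configured as in the target | C=C(C=O)C(C)(C)[C@@]1(CCC(C)(C)O[Si](C)(C)C(C)(C)C)C(=O)C(C(=O)c2ccc(O[Si](C(C)C)(C(C)C)C(C)C)c(O[Si](C(C)C)(C(C)C)C(C)C)c2)=C(OC)C(C[C@@H](CC=C(C)C)C(C)=C)=C1OC(C)=O | intermediate (not isolated)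
31 | potassium (E)-enolate of the (1R,5R)-bicyclic C7 aldehyde | C=C(C)[C@H](CC=C(C)C)C[C@@]12C/C(=C\[O-])C(C)(C)[C@@](CCC(C)(C)O[Si](C)(C)C(C)(C)C)(C(=O)C(C(=O)c3ccc(O[Si](C(C)C)(C(C)C)C(C)C)c(O[Si](C(C)C)(C(C)C)C(C)C)c3)=C1OC)C2=O.[K+] | intermediate (not isolated)
32 | (1R,5R)-3-[3,4-bis(triisopropylsilyloxy)benzoyl]-1-[3-(tert-butyldimethylsilyloxy)-3-methylbutyl]-4-methoxy-8,8-dimethyl-5-[(2R)-5-methyl-2-(prop-1-en-2-yl)hex-4-enyl]-7-[(E)-(trifluoromethanesulfonyloxy)methylidene]bicyclo[3.3.1]non-3-ene-2,9-dione | C=C(C)[C@H](CC=C(C)C)C[C@@]12C/C(=C\OS(=O)(=O)C(F)(F)F)C(C)(C)[C@@](CCC(C)(C)O[Si](C)(C)C(C)(C)C)(C(=O)C(C(=O)c3ccc(O[Si](C(C)C)(C(C)C)C(C)C)c(O[Si](C(C)C)(C(C)C)C(C)C)c3)=C1OC)C2=O | intermediate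
33 | the 7-[(E)-2-oxoethylidene] analogue of 32 (exocyclic enal) | C=C(C)[C@H](CC=C(C)C)C[C@@]12C/C(=C\C=O)C(C)(C)[C@@](CCC(C)(C)O[Si](C)(C)C(C)(C)C)(C(=O)C(C(=O)c3ccc(O[Si](C(C)C)(C(C)C)C(C)C)c(O[Si](C(C)C)(C(C)C)C(C)C)c3)=C1OC)C2=O | intermediate
34 | the 7-endo-(2-oxoethyl) analogue (C7–H exo) | C=C(C)[C@H](CC=C(C)C)C[C@@]12C[C@@H](CC=O)C(C)(C)[C@@](CCC(C)(C)O[Si](C)(C)C(C)(C)C)(C(=O)C(C(=O)c3ccc(O[Si](C(C)C)(C(C)C)C(C)C)c(O[Si](C(C)C)(C(C)C)C(C)C)c3)=C1OC)C2=O | intermediate
35 | the 7-endo-(3-methylbut-2-enyl) analogue: O4 methyl ether, TBS and TIPS groups in place | C=C(C)[C@H](CC=C(C)C)C[C@@]12C[C@@H](CC=C(C)C)C(C)(C)[C@@](CCC(C)(C)O[Si](C)(C)C(C)(C)C)(C(=O)C(C(=O)c3ccc(O[Si](C(C)C)(C(C)C)C(C)C)c(O[Si](C(C)C)(C(C)C)C(C)C)c3)=C1OC)C2=O | intermediate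
36 | silyl-protected target (4-hydroxy enol free) | C=C(C)[C@H](CC=C(C)C)C[C@@]12C[C@@H](CC=C(C)C)C(C)(C)[C@@](CCC(C)(C)O[Si](C)(C)C(C)(C)C)(C(=O)C(C(=O)c3ccc(O[Si](C(C)C)(C(C)C)C(C)C)c(O[Si](C(C)C)(C(C)C)C(C)C)c3)=C1O)C2=O | intermediate
37 | (1R,5R,7R)-3-(3,4-dihydroxybenzoyl)-4-hydroxy-1-(3-hydroxy-3-methylbutyl)-8,8-dimethyl-7-(3-methylbut-2-enyl)-5-[(2R)-5-methyl-2-(prop-1-en-2-yl)hex-4-enyl]bicyclo[3.3.1]non-3-ene-2,9-dione | C=C(C)[C@H](CC=C(C)C)C[C@@]12C[C@@H](CC=C(C)C)C(C)(C)[C@@](CCC(C)(C)O)(C(=O)C(C(=O)c3ccc(O)c(O)c3)=C1O)C2=O | target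

**Step count**
Total: 22 steps. Longest linear sequence: 15 steps (steps 1–4, then 12–22).

**Steps most likely to fail**

Step 17. The face selection in the [3,3] shift may be poor, since the chiral Lewis acid has to discriminate the faces of a fully substituted arene and can also bind the aroyl carbonyl together with O4 instead of O2. The dienone may also revert to the ether before the Michael trap. The fallback uses only known reaction types, sets out from 29 and comes back at 32. Heating 29 in toluene at 110 °C would bring about the thermal ortho‑Claisen shift followed by a Cope shift (the para‑Claisen rearrangement of an aryl prenyl‑type ether whose ortho positions are blocked), which moves the side chain with its CH2 terminus to C5 and gives the cross‑conjugated C5‑quaternary dienone F1 together with its C5 epimer. Treatment with KOt‑Bu in THF would then cleave the enol acetate and close the C1–C8 bond by intramolecular Michael addition of C1 to the β,β‑dimethyl enal, the closure known from alkylative dearomatisation–annulation of acylphloroglucinols. Trapping with PhNTf2 would give 32 and its diastereomer with the opposite core configuration; each is a single enantiomer, and they would be separated by chromatography.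

Step 12. E2 elimination of the β‑branched iodide (its β‑hydrogen is allylic) and slow substitution at the di‑ortho‑substituted aryl metal may both lower the yield. The fallback reverses the polarity, sets out from 21 and comes back at 24. Compound 21 would be lithiated as in step 12 and quenched with iodine to give the aryl iodide F2. Iodide 9 would be converted with zinc dust and LiCl in THF into (S)-lavandulylzinc iodide F3. A Negishi coupling of F2 with F3 (Pd(OAc)2, SPhos, THF, 50 °C) would then give 24.

Step 18. The alkenylpalladium intermediate may capture hydride before CO inserts (giving the exocyclic methylene compound), or CO insertion may be slow at the hindered alkene. The fallback goes through the ester oxidation level, sets out from 32 and comes back at 34. Palladium‑catalysed methoxycarbonylation of 32 (Pd(OAc)2, dppp, CO, MeOH, Et3N, DMF) would give the methyl enoate F4. Conjugate reduction with Stryker's reagent, again from the exo face, would give the saturated 7‑endo methyl ester F5. Half‑reduction with DIBAL‑H (1.05 equiv, CH2Cl2, −78 °C) would give aldehyde 34.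

**Further compounds**
F1 | step 17 | cross-conjugated dienone: C5 quaternary (lavandulyl and 2-formyl-3-methylbut-2-enyl), C2 ketone, C4 methyl enol ether, C9 enol acetate; epimer shown is the one that leads to 32 | C=C(C)[C@H](CC=C(C)C)C[C@@]1(CC(C=O)=C(C)C)C(OC)=C(C(=O)c2ccc(O[Si](C(C)C)(C(C)C)C(C)C)c(O[Si](C(C)C)(C(C)C)C(C)C)c2)C(=O)C(CCC(C)(C)O[Si](C)(C)C(C)(C)C)=C1OC(C)=O
F2 | step 12 | aryl iodide from 21 (iodine between OMe and OMOM) | COCOc1c(I)c(OC)cc(OCOC)c1CCC(C)(C)O[Si](C)(C)C(C)(C)C
F3 | step 12 | (S)-lavandulylzinc iodide | C=C(C)[C@H](CC=C(C)C)C[Zn]I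
F4 | step 18 | methyl (E)-enoate: the 7-(2-methoxy-2-oxoethylidene) analogue of 32 | C=C(C)[C@H](CC=C(C)C)C[C@@]12C/C(=C\C(=O)OC)C(C)(C)[C@@](CCC(C)(C)O[Si](C)(C)C(C)(C)C)(C(=O)C(C(=O)c3ccc(O[Si](C(C)C)(C(C)C)C(C)C)c(O[Si](C(C)C)(C(C)C)C(C)C)c3)=C1OC)C2=O
F5 | step 18 | saturated ester: the 7-endo-(2-methoxy-2-oxoethyl) analogue | C=C(C)[C@H](CC=C(C)C)C[C@@]12C[C@@H](CC(=O)OC)C(C)(C)[C@@](CCC(C)(C)O[Si](C)(C)C(C)(C)C)(C(=O)C(C(=O)c3ccc(O[Si](C(C)C)(C(C)C)C(C)C)c(O[Si](C(C)C)(C(C)C)C(C)C)c3)=C1OC)C2=O
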